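**Plan**

- Retrosynthesis: the eleven O–benzyl bonds are cut first. Next comes the C4–C4a bond of the upper unit, which opens ring C to an acyclic C2–C3–C4 chain hanging on the ring A oxygen. Then the C4–C8(D) interflavan bond is cut (aldehyde plus C8-lithiated ring D), then the C2–O1 aryl ether bond (epoxide opening), back to a cinnamyl alcohol.
- Forward: fragment 1 (rings A and B on an acyclic aldehyde) is built from 3,4,5-tris(benzyloxy)benzaldehyde and 3-(benzyloxy)phenol. Fragment 2 (rings D, E, F) comes from natural (−)-epigallocatechin. The fragments are joined at C4–C8(D), and ring C is closed last.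
- Enabling feature: C4 is benzylic to ring D, whose C8 has oxygen on both ortho carbons (O1 of ring F, C7–O) and on the para carbon (C5–O), so C4 ionises under mild acid to a quinone-methide-type cation. C4a of ring A is para to the C7 oxygen and ortho to O1, so ring A is a matched, tethered nucleophile.
- Stereochemistry: upper C3 comes from the Sharpless epoxidation, upper C2 from SN2 inversion by the phenoxide, and upper C4 from the cyclisation under 1,2-induction by C3. The lower C2 and C3 come from the chiral pool.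
- The 4→8 regiochemistry is fixed by bromination and lithiation at C8 of ring D, not by a biased electrophilic coupling.

Key step: step 13

Remark: carbinol 17 is carried as the mixture of epimers at its new carbinol carbon, because that centre becomes trigonal in step 13; its SMILES has no descriptor at that atom.

**Route**

Step 1
Reactants: 1 3,4,5-tris(benzyloxy)benzaldehyde; 2 triethyl phosphonoacetate
Product: 3 ethyl (E)-3-[3,4,5-tris(benzyloxy)phenyl]prop-2-enoate
Conditions: NaH, THF, 0 °C → rt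
Reagents that add atoms: none
Why: Horner–Wadsworth–Emmons olefination of an aromatic aldehyde with a stabilised phosphonate anion should give the (E)-cinnamate.

Step 2
Reactants: 3 ethyl (E)-3-[3,4,5-tris(benzyloxy)phenyl]prop-2-enoate
Product: 4 (E)-3-[3,4,5-tris(benzyloxy)phenyl]prop-2-en-1-ol
Conditions: iBu2AlH (2.5 equiv), CH2Cl2, −78 → 0 °C; aq. potassium sodium tartrate
Reagents that add atoms: none
Why: 1,2-reduction of a conjugated ester with iBu2AlH is the standard route to (E)-cinnamyl alcohols and leaves the alkene and benzyl ethers untouched.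

Step 3
Reactants: 4 (E)-3-[3,4,5-tris(benzyloxy)phenyl]prop-2-en-1-ol
Product: 5 [(2S,3S)-3-[3,4,5-tris(benzyloxy)phenyl]oxiran-2-yl]methanol
Conditions: Ti(OiPr)4 (10 mol %), L-(+)-diisopropyl tartrate (12 mol %), t-BuOOH (2 equiv), 4 Å MS, CH2Cl2, −20 °C
Reagents that add atoms: tert-butyl hydroperoxide, CC(C)(C)OO
Why: Sharpless asymmetric epoxidation of an (E)-allylic alcohol, in which the L-(+)-tartrate ligand directs oxygen to the face that gives the (2S,3S)-epoxy alcohol and so fixes the future upper C3.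

Step 4
Reactants: 5 [(2S,3S)-3-[3,4,5-tris(benzyloxy)phenyl]oxiran-2-yl]methanol; 6 3-(benzyloxy)phenol
Product: 7 (2S,3R)-3-[3-(benzyloxy)phenoxy]-3-[3,4,5-tris(benzyloxy)phenyl]propane-1,2-diol
Conditions: 6 (1.5 equiv), NaOH (1.2 equiv), H2O–1,4-dioxane, 70 °C
Reagents that add atoms: none
Why: Phenoxide opening of a 3-aryl-2,3-epoxy alcohol should occur at the activated benzylic carbon by SN2 with inversion, which sets the aryl ether centre (future C2) anti to the untouched carbinol (future C3), the 2,3-trans pattern.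

Step 5
Reactants: 7 (2S,3R)-3-[3-(benzyloxy)phenoxy]-3-[3,4,5-tris(benzyloxy)phenyl]propane-1,2-diol
Product: 8 (2S,3R)-3-[3-(benzyloxy)phenoxy]-3-[3,4,5-tris(benzyloxy)phenyl]-1-(trityloxy)propan-2-ol
Conditions: TrCl (1.1 equiv), Et3N, DMAP (cat.), CH2Cl2, rt
Reagents that add atoms: trityl chloride, ClC(c1ccccc1)(c1ccccc1)c1ccccc1
Why: Selective tritylation, in which the bulky trityl chloride should react only with the primary hydroxyl.

Step 6
Reactants: 8 (2S,3R)-3-[3-(benzyloxy)phenoxy]-3-[3,4,5-tris(benzyloxy)phenyl]-1-(trityloxy)propan-2-ol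
Product: 9 (2S,3R)-2-(benzyloxy)-3-[3-(benzyloxy)phenoxy]-3-[3,4,5-tris(benzyloxy)phenyl]propyl trityl ether
Conditions: NaH, BnBr, Bu4NI (cat.), THF–DMF, 0 °C → rt
Reagents that add atoms: benzyl bromide, BrCc1ccccc1
Why: Williamson benzylation of the secondary alkoxide, and since a trityl ether does not migrate under base the benzyl group should end on the future C3 oxygen.

Step 7
Reactants: 9 (2S,3R)-2-(benzyloxy)-3-[3-(benzyloxy)phenoxy]-3-[3,4,5-tris(benzyloxy)phenyl]propyl trityl ether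
Product: 10 (2S,3R)-2-(benzyloxy)-3-[3-(benzyloxy)phenoxy]-3-[3,4,5-tris(benzyloxy)phenyl]propan-1-ol
Conditions: camphorsulfonic acid (cat.), MeOH–CH2Cl2, 0 °C → rt
Reagents that add atoms: none
Why: Acid-catalysed methanolysis of the trityl ether through the trityl cation should be far faster than cleavage of the benzyl or aryl ethers.

Step 8
Reactants: 10 (2S,3R)-2-(benzyloxy)-3-[3-(benzyloxy)phenoxy]-3-[3,4,5-tris(benzyloxy)phenyl]propan-1-ol
Product: 11 (2R,3R)-2-(benzyloxy)-3-[3-(benzyloxy)phenoxy]-3-[3,4,5-tris(benzyloxy)phenyl]propanal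
Conditions: Dess–Martin periodinane, pyridine, CH2Cl2, 0 °C → rt; used at once
Reagents that add atoms: none
Why: Dess–Martin oxidation under buffered, non-basic conditions should give the aldehyde without epimerising the α-benzyloxy centre or eliminating the β-aryloxide.

Step 9
Reactants: 12 (−)-epigallocatechin
Product: 13 (2R,3R)-5,7-bis(benzyloxy)-2-[3,4,5-tris(benzyloxy)phenyl]chroman-3-ol
Conditions: BnBr (5.5 equiv), K2CO3, DMF, 0 °C → rt, under Ar
Reagents that add atoms: benzyl bromide, BrCc1ccccc1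
Why: Williamson benzylation of the five phenols with a carbonate base too weak to deprotonate the C3 alcohol, with both stereocentres carried over unchanged from the natural flavan-3-ol.

Step 10
Reactants: 13 (2R,3R)-5,7-bis(benzyloxy)-2-[3,4,5-tris(benzyloxy)phenyl]chroman-3-ol
Product: 14 (2R,3R)-5,7-bis(benzyloxy)-8-bromo-2-[3,4,5-tris(benzyloxy)phenyl]chroman-3-ol
Conditions: NBS (1.0 equiv), CH2Cl2, −40 → 0 °C
Reagents that add atoms: N-bromosuccinimide, BrN1C(=O)CCC1=O
Why: Electrophilic aromatic bromination of the phloroglucinol-type ring D, which in benzylated flavan-3-ols takes place at C8 rather than at C6 flanked by two benzyloxy groups, and which is far faster than attack on ring E.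

Step 11
Reactants: 14 (2R,3R)-5,7-bis(benzyloxy)-8-bromo-2-[3,4,5-tris(benzyloxy)phenyl]chroman-3-ol
Product: 15 (2R,3R)-3,5,7-tris(benzyloxy)-8-bromo-2-[3,4,5-tris(benzyloxy)phenyl]chromane
Conditions: NaH, BnBr, DMF, 0 °C → rt
Reagents that add atoms: benzyl bromide, BrCc1ccccc1
Why: Williamson benzylation of the secondary alcohol removes the only acidic proton before the organolithium step.

Step 12
Reactants: 15 (2R,3R)-3,5,7-tris(benzyloxy)-8-bromo-2-[3,4,5-tris(benzyloxy)phenyl]chromane; 11 (2R,3R)-2-(benzyloxy)-3-[3-(benzyloxy)phenoxy]-3-[3,4,5-tris(benzyloxy)phenyl]propanal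
Product: 17 (1RS,2S,3R)-2-(benzyloxy)-3-[3-(benzyloxy)phenoxy]-1-[(2R,3R)-3,5,7-tris(benzyloxy)-2-[3,4,5-tris(benzyloxy)phenyl]chroman-8-yl]-3-[3,4,5-tris(benzyloxy)phenyl]propan-1-ol, via 8-lithio flavan 16 (not isolated)
Conditions: 15 (1.3 equiv), t-BuLi (2.6 equiv), THF, −78 °C; then 11, −78 °C; H2O quench; Et3N-washed SiO2
Reagents that add atoms: none
Why: Bromine–lithium exchange followed by 1,2-addition of the C8 aryllithium to the aldehyde should form the interflavan bond at C8 of ring D with no 4→6 isomer possible, and the new carbinol centre needs no control because step 13 makes it planar.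

Step 13
Reactants: 17 (1RS,2S,3R)-2-(benzyloxy)-3-[3-(benzyloxy)phenoxy]-1-[(2R,3R)-3,5,7-tris(benzyloxy)-2-[3,4,5-tris(benzyloxy)phenyl]chroman-8-yl]-3-[3,4,5-tris(benzyloxy)phenyl]propan-1-ol
Product: 19 (2R,3S,4S)-3,7-bis(benzyloxy)-4-[(2R,3R)-3,5,7-tris(benzyloxy)-2-[3,4,5-tris(benzyloxy)phenyl]chroman-8-yl]-2-[3,4,5-tris(benzyloxy)phenyl]chromane, via benzylic cation 18 (not isolated)
Conditions: BF3·OEt2 (0.2 equiv), CH2Cl2 (0.01 M), −78 → −30 °C
Reagents that add atoms: none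
Why: The Lewis acid should ionise only the C4 carbinol, because C4 is benzylic to ring D with two ortho oxygens and one para oxygen (a quinone-methide-type oxocarbenium), while the ring B benzylic ether at C2 stays intact; the tethered ring A then attacks C4 through its carbon para to the C7 benzyloxy group and ortho to O1 (the future C4a) and rearomatises, returning the proton so the acid turns over. The closest known reaction type is the intramolecular Friedel–Crafts cyclialkylation of 1-aryl-3-aryloxypropan-1-ols to 4-arylchromans. Ring C closes in the 6-exo-trig mode, the C4=C8(D) π-bond of the delocalised cation lying outside the new ring. C4 is controlled by C3 through A(1,3) strain: the C3–H bond lies in the plane of the cation next to the ortho-disubstituted ring D, the C3 benzyloxy group and C2 sit on opposite faces, and ring A, tethered through C2–O1, attacks anti to the benzyloxy group in a chair-like transition state with all three substituents equatorial, so both carbinol epimers should converge on the 3,4-trans (4S) product. The step needs regioselectivity on ring A, six-ring closure in preference to five-ring closure, and no elimination. The carbon between the two ring A oxygens is the more hindered site, closure through ring B would give a strained indane from a less nucleophilic carbon, the in-plane C3–H cannot align with the empty orbital for proton loss or hydride shift, and high dilution suppresses intermolecular capture.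

Step 14
Reactants: 19 (2R,3S,4S)-3,7-bis(benzyloxy)-4-[(2R,3R)-3,5,7-tris(benzyloxy)-2-[3,4,5-tris(benzyloxy)phenyl]chroman-8-yl]-2-[3,4,5-tris(benzyloxy)phenyl]chromane
Product: 20 (2R,3S,4S)-2-(3,4,5-trihydroxyphenyl)-4-[(2R,3R)-3,5,7-trihydroxy-2-(3,4,5-trihydroxyphenyl)chroman-8-yl]chromane-3,7-diol (robinetinidol-(4α→8)-epigallocatechin)
Conditions: H2 (1 atm), Pd(OH)2/C, THF–MeOH–H2O, rt; filtration under Ar
Reagents that add atoms: none
Why: Hydrogenolysis of all eleven benzyl ethers under neutral conditions should free the phenols and both C3 alcohols without cleaving the interflavan bond or the benzylic pyran C–O bonds.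

**Compound list**

1 | 3,4,5-tris(benzyloxy)benzaldehyde | O=Cc1cc(OCc2ccccc2)c(OCc2ccccc2)c(OCc2ccccc2)c1 | starting material
2 | triethyl phosphonoacetate | CCOC(=O)CP(=O)(OCC)OCC | starting material
3 | ethyl (E)-3-[3,4,5-tris(benzyloxy)phenyl]prop-2-enoate | CCOC(=O)/C=C/c1cc(OCc2ccccc2)c(OCc2ccccc2)c(OCc2ccccc2)c1 | intermediate
4 | (E)-3-[3,4,5-tris(benzyloxy)phenyl]prop-2-en-1-ol | OC/C=C/c1cc(OCc2ccccc2)c(OCc2ccccc2)c(OCc2ccccc2)c1 | intermediate
5 | [(2S,3S)-3-[3,4,5-tris(benzyloxy)phenyl]oxiran-2-yl]methanol | OC[C@@H]1O[C@H]1c1cc(OCc2ccccc2)c(OCc2ccccc2)c(OCc2ccccc2)c1 | intermediate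
6 | 3-(benzyloxy)phenol | Oc1cccc(OCc2ccccc2)c1 | starting material
7 | (2S,3R)-3-[3-(benzyloxy)phenoxy]-3-[3,4,5-tris(benzyloxy)phenyl]propane-1,2-diol | c1ccccc1COc1cccc(c1)O[C@H](c1cc(OCc2ccccc2)c(OCc2ccccc2)c(OCc2ccccc2)c1)[C@@H](O)CO | intermediate
8 | (2S,3R)-3-[3-(benzyloxy)phenoxy]-3-[3,4,5-tris(benzyloxy)phenyl]-1-(trityloxy)propan-2-ol | c1ccccc1COc1cccc(c1)O[C@H](c1cc(OCc2ccccc2)c(OCc2ccccc2)c(OCc2ccccc2)c1)[C@@H](O)COC(c1ccccc1)(c1ccccc1)c1ccccc1 | intermediate
9 | (2S,3R)-2-(benzyloxy)-3-[3-(benzyloxy)phenoxy]-3-[3,4,5-tris(benzyloxy)phenyl]propyl trityl ether | c1ccccc1COc1cccc(c1)O[C@H](c1cc(OCc2ccccc2)c(OCc2ccccc2)c(OCc2ccccc2)c1)[C@@H](OCc1ccccc1)COC(c1ccccc1)(c1ccccc1)c1ccccc1 | intermediate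
10 | (2S,3R)-2-(benzyloxy)-3-[3-(benzyloxy)phenoxy]-3-[3,4,5-tris(benzyloxy)phenyl]propan-1-ol | c1ccccc1COc1cccc(c1)O[C@H](c1cc(OCc2ccccc2)c(OCc2ccccc2)c(OCc2ccccc2)c1)[C@@H](OCc1ccccc1)CO | intermediate
11 | (2R,3R)-2-(benzyloxy)-3-[3-(benzyloxy)phenoxy]-3-[3,4,5-tris(benzyloxy)phenyl]propanal | c1ccccc1COc1cccc(c1)O[C@H](c1cc(OCc2ccccc2)c(OCc2ccccc2)c(OCc2ccccc2)c1)[C@@H](OCc1ccccc1)C=O | intermediate
12 | (−)-epigallocatechin, (2R,3R)-2-(3,4,5-trihydroxyphenyl)chromane-3,5,7-triol | Oc1cc(O)c2c(c1)O[C@H](c1cc(O)c(O)c(O)c1)[C@H](O)C2 | starting material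
13 | (2R,3R)-5,7-bis(benzyloxy)-2-[3,4,5-tris(benzyloxy)phenyl]chroman-3-ol | c1ccccc1COc1cc(OCc3ccccc3)c2c(c1)O[C@H](c1cc(OCc3ccccc3)c(OCc3ccccc3)c(OCc3ccccc3)c1)[C@H](O)C2 | intermediate
14 | (2R,3R)-5,7-bis(benzyloxy)-8-bromo-2-[3,4,5-tris(benzyloxy)phenyl]chroman-3-ol | Brc1c(OCc3ccccc3)cc(OCc3ccccc3)c2c1O[C@H](c1cc(OCc3ccccc3)c(OCc3ccccc3)c(OCc3ccccc3)c1)[C@H](O)C2 | intermediate
15 | (2R,3R)-3,5,7-tris(benzyloxy)-8-bromo-2-[3,4,5-tris(benzyloxy)phenyl]chromane | Brc1c(OCc3ccccc3)cc(OCc3ccccc3)c2c1O[C@H](c1cc(OCc3ccccc3)c(OCc3ccccc3)c(OCc3ccccc3)c1)[C@H](OCc1ccccc1)C2 | intermediate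
16 | [(2R,3R)-3,5,7-tris(benzyloxy)-2-[3,4,5-tris(benzyloxy)phenyl]chroman-8-yl]lithium | [Li]c1c(OCc3ccccc3)cc(OCc3ccccc3)c2c1O[C@H](c1cc(OCc3ccccc3)c(OCc3ccccc3)c(OCc3ccccc3)c1)[C@H](OCc1ccccc1)C2 | intermediate (not isolated)
17 | (1RS,2S,3R)-2-(benzyloxy)-3-[3-(benzyloxy)phenoxy]-1-[(2R,3R)-3,5,7-tris(benzyloxy)-2-[3,4,5-tris(benzyloxy)phenyl]chroman-8-yl]-3-[3,4,5-tris(benzyloxy)phenyl]propan-1-ol | c1ccccc1COc1cccc(c1)O[C@H](c1cc(OCc2ccccc2)c(OCc2ccccc2)c(OCc2ccccc2)c1)[C@@H](OCc1ccccc1)C(O)c1c(OCc3ccccc3)cc(OCc3ccccc3)c2c1O[C@H](c1cc(OCc3ccccc3)c(OCc3ccccc3)c(OCc3ccccc3)c1)[C@H](OCc1ccccc1)C2 | intermediate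
18 | C4 benzylic cation of 17 stabilised by ring D, as its hydroxytrifluoroborate ion pair | c1ccccc1COc1cccc(c1)O[C@H](c1cc(OCc2ccccc2)c(OCc2ccccc2)c(OCc2ccccc2)c1)[C@@H](OCc1ccccc1)[CH+]c1c(OCc3ccccc3)cc(OCc3ccccc3)c2c1O[C@H](c1cc(OCc3ccccc3)c(OCc3ccccc3)c(OCc3ccccc3)c1)[C@H](OCc1ccccc1)C2.O[B-](F)(F)F | intermediate (not isolated)
19 | (2R,3S,4S)-3,7-bis(benzyloxy)-4-[(2R,3R)-3,5,7-tris(benzyloxy)-2-[3,4,5-tris(benzyloxy)phenyl]chroman-8-yl]-2-[3,4,5-tris(benzyloxy)phenyl]chromane | c1ccccc1COc1ccc2c(c1)O[C@H](c1cc(OCc3ccccc3)c(OCc3ccccc3)c(OCc3ccccc3)c1)[C@@H](OCc1ccccc1)[C@@H]2c1c(OCc3ccccc3)cc(OCc3ccccc3)c2c1O[C@H](c1cc(OCc3ccccc3)c(OCc3ccccc3)c(OCc3ccccc3)c1)[C@H](OCc1ccccc1)C2 | intermediate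
20 | (2R,3S,4S)-2-(3,4,5-trihydroxyphenyl)-4-[(2R,3R)-3,5,7-trihydroxy-2-(3,4,5-trihydroxyphenyl)chroman-8-yl]chromane-3,7-diol | Oc1ccc2c(c1)O[C@H](c1cc(O)c(O)c(O)c1)[C@@H](O)[C@@H]2c1c(O)cc(O)c2c1O[C@H](c1cc(O)c(O)c(O)c1)[C@H](O)C2 | target

**Step count**

Total: 14 steps. Longest linear sequence: 11 steps (steps 1 to 8, then 12, 13, 14).

**Steps most likely to fail**

Step 13. Ring A may attack through the carbon between its two oxygens, ring B may close a five-membered ring instead, or the facial preference at C4 may be weak. The fallback reverses the order of bond formation at C4. Setting out from aldehyde 11, BF3·OEt2 in CH2Cl2 at −78 °C would close ring C first by intramolecular Friedel–Crafts hydroxyalkylation to the flavan-3,4-diol derivative (2R,3S,4RS)-3,7-bis(benzyloxy)-2-[3,4,5-tris(benzyloxy)phenyl]chroman-4-ol F1. Condensation of F1 with an excess of the ring D nucleophile 13 (Me3SiOTf, CH2Cl2, −78 °C) would then form the C4–C8 bond by the classical flavan-4-yl cation route. After chromatographic removal of any 4β and 4→6 isomers this gives (2R,3S,4S)-3,7-bis(benzyloxy)-4-[(2R,3R)-5,7-bis(benzyloxy)-3-hydroxy-2-[3,4,5-tris(benzyloxy)phenyl]chroman-8-yl]-2-[3,4,5-tris(benzyloxy)phenyl]chromane F2. Hydrogenolysis of F2 under the conditions of step 14 comes back to the route at 20.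

Step 12. The hindered aryllithium may deprotonate the aldehyde, after which the β-aryloxide is eliminated; the bromine–lithium exchange may also be incomplete. The fallback replaces direct addition by acylation and reduction. Setting out from 11, Pinnick oxidation (NaClO2, NaH2PO4, 2-methyl-2-butene, t-BuOH–H2O) would give (2R,3R)-2-(benzyloxy)-3-[3-(benzyloxy)phenoxy]-3-[3,4,5-tris(benzyloxy)phenyl]propanoic acid F3. Coupling with N,O-dimethylhydroxylamine hydrochloride (EDC·HCl, N-methylmorpholine, CH2Cl2) would give the Weinreb amide (2R,3R)-2-(benzyloxy)-3-[3-(benzyloxy)phenoxy]-N-methoxy-N-methyl-3-[3,4,5-tris(benzyloxy)phenyl]propanamide F4. Aryllithium 16 at −78 °C would add once, through the chelated tetrahedral intermediate, to give (2R,3R)-2-(benzyloxy)-3-[3-(benzyloxy)phenoxy]-1-[(2R,3R)-3,5,7-tris(benzyloxy)-2-[3,4,5-tris(benzyloxy)phenyl]chroman-8-yl]-3-[3,4,5-tris(benzyloxy)phenyl]propan-1-one F5. Luche reduction of F5 (NaBH4, CeCl3·7H2O, MeOH–THF, −40 °C) comes back to the route at 17.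

Step 4. The epoxide may be opened at the wrong carbon after Payne rearrangement, or the benzylic centre may lose configuration through an SN1 pathway at the electron-rich ring B. The fallback builds the same two stereocentres by aldol reaction and Mitsunobu inversion. It sets out from aldehyde 1 and uses (R)-4-benzyl-3-[(benzyloxy)acetyl]oxazolidin-2-one F6, made from (R)-4-benzyloxazolidin-2-one and benzyloxyacetyl chloride (n-BuLi, THF, −78 °C). An Evans syn-aldol reaction of F6 with 1 (Bu2BOTf, iPr2NEt, CH2Cl2, −78 → 0 °C) would give (R)-4-benzyl-3-[(2R,3S)-2-(benzyloxy)-3-hydroxy-3-[3,4,5-tris(benzyloxy)phenyl]propanoyl]oxazolidin-2-one F7. Mitsunobu etherification of F7 with phenol 6 (PPh3, diisopropyl azodicarboxylate, toluene, 0 °C) would invert the benzylic carbon and give (R)-4-benzyl-3-[(2R,3R)-2-(benzyloxy)-3-[3-(benzyloxy)phenoxy]-3-[3,4,5-tris(benzyloxy)phenyl]propanoyl]oxazolidin-2-one F8. Reductive removal of the auxiliary from F8 (LiBH4, THF–MeOH, 0 °C) comes back to the route at 10, bypassing compounds 3 to 5 and 7 to 9.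

**Further compounds**

F1 | step 13 | (2R,3S,4RS)-3,7-bis(benzyloxy)-2-[3,4,5-tris(benzyloxy)phenyl]chroman-4-ol | c1ccccc1COc1ccc2c(c1)O[C@H](c1cc(OCc3ccccc3)c(OCc3ccccc3)c(OCc3ccccc3)c1)[C@@H](OCc1ccccc1)C2O
F2 | step 13 | (2R,3S,4S)-3,7-bis(benzyloxy)-4-[(2R,3R)-5,7-bis(benzyloxy)-3-hydroxy-2-[3,4,5-tris(benzyloxy)phenyl]chroman-8-yl]-2-[3,4,5-tris(benzyloxy)phenyl]chromane | c1ccccc1COc1ccc2c(c1)O[C@H](c1cc(OCc3ccccc3)c(OCc3ccccc3)c(OCc3ccccc3)c1)[C@@H](OCc1ccccc1)[C@@H]2c1c(OCc3ccccc3)cc(OCc3ccccc3)c2c1O[C@H](c1cc(OCc3ccccc3)c(OCc3ccccc3)c(OCc3ccccc3)c1)[C@H](O)C2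
F3 | step 12 | (2R,3R)-2-(benzyloxy)-3-[3-(benzyloxy)phenoxy]-3-[3,4,5-tris(benzyloxy)phenyl]propanoic acid | c1ccccc1COc1cccc(c1)O[C@H](c1cc(OCc2ccccc2)c(OCc2ccccc2)c(OCc2ccccc2)c1)[C@@H](OCc1ccccc1)C(=O)O
F4 | step 12 | (2R,3R)-2-(benzyloxy)-3-[3-(benzyloxy)phenoxy]-N-methoxy-N-methyl-3-[3,4,5-tris(benzyloxy)phenyl]propanamide | c1ccccc1COc1cccc(c1)O[C@H](c1cc(OCc2ccccc2)c(OCc2ccccc2)c(OCc2ccccc2)c1)[C@@H](OCc1ccccc1)C(=O)N(C)OC
F5 | step 12 | (2R,3R)-2-(benzyloxy)-3-[3-(benzyloxy)phenoxy]-1-[(2R,3R)-3,5,7-tris(benzyloxy)-2-[3,4,5-tris(benzyloxy)phenyl]chroman-8-yl]-3-[3,4,5-tris(benzyloxy)phenyl]propan-1-one | c1ccccc1COc1cccc(c1)O[C@H](c1cc(OCc2ccccc2)c(OCc2ccccc2)c(OCc2ccccc2)c1)[C@@H](OCc1ccccc1)C(=O)c1c(OCc3ccccc3)cc(OCc3ccccc3)c2c1O[C@H](c1cc(OCc3ccccc3)c(OCc3ccccc3)c(OCc3ccccc3)c1)[C@H](OCc1ccccc1)C2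
F6 | step 4 | (R)-4-benzyl-3-[(benzyloxy)acetyl]oxazolidin-2-one | O=C(COCc1ccccc1)N1[C@H](Cc2ccccc2)COC1=O
F7 | step 4 | (R)-4-benzyl-3-[(2R,3S)-2-(benzyloxy)-3-hydroxy-3-[3,4,5-tris(benzyloxy)phenyl]propanoyl]oxazolidin-2-one | O[C@@H](c1cc(OCc2ccccc2)c(OCc2ccccc2)c(OCc2ccccc2)c1)[C@@H](OCc1ccccc1)C(=O)N1[C@H](Cc2ccccc2)COC1=O
F8 | step 4 | (R)-4-benzyl-3-[(2R,3R)-2-(benzyloxy)-3-[3-(benzyloxy)phenoxy]-3-[3,4,5-tris(benzyloxy)phenyl]propanoyl]oxazolidin-2-one | c1ccccc1COc1cccc(c1)O[C@H](c1cc(OCc2ccccc2)c(OCc2ccccc2)c(OCc2ccccc2)c1)[C@@H](OCc1ccccc1)C(=O)N1[C@H](Cc2ccccc2)COC1=O
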